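**Retrosynthetic overview**
1. Absinthin 8 ⇒ cut C2–C2′ and C5–C3′ (the norbornene ring, formed last) ⇒ two molecules of the 1αH-guaia-2,4-dien-10β-ol-olide 7.
2. 7 ⇒ suprafacial [1,5]-H shift (H-5α to C1α) from the 5αH-1,3-diene 6 ⇒ C1–O cleavage of the 1β,10β-epoxy-Δ3-guaianolide 5. The tertiary C10–O centre travels as an epoxide, so no carbinol inversion is needed.
3. 5 ⇒ dehydration of epoxy alcohol 4 ⇒ key operation. The ten-membered ring of germacranolide 2 is folded across C1–C5, which makes the cyclopentane and cycloheptene at once. The new Δ1(10) olefin is then epoxidised in the same flask (oxirane).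
4. 2 ⇒ conjugate reduction (sets C11) of parthenolide 1, which supplies the lactone ring, C6, C7 and the 4,5-epoxide trigger.
5. Ring order: lactone (bought) → five- and seven-membered carbocycles plus oxirane (one flask) → oxirane spent → bridging ring of the norbornene (dimerisation).

Assumption: (−)-parthenolide, sold as a bulk isolate from feverfew or Magnolia root bark, is the commercial starting material. Germacrane/guaiane numbering is used, with primes for the dienophile half.

**Step 1**
Reactants: 1 (−)-parthenolide
Product: 2 (11S)-11βH,13-dihydroparthenolide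
Conditions: NaBH4 (1 equiv), MeOH, 0 °C, 30 min
Reagents that add atoms: none
Why: This is a conjugate (1,4-) hydride reduction of the α-methylene-γ-butyrolactone in which the lactone enolate is protonated on its β-face, anti to the adjacent axial H-7α, giving the 11βH (11S, α-methyl) epimer that methoxide equilibration also favours, while the epoxide, the trisubstituted olefin and the lactone C=O survive at 0 °C.

**Step 2**
Reactants: 2 (11S)-11βH,13-dihydroparthenolide
Product: 4 1β,10β-epoxy-4α-hydroxy-5αH,11βH-guaian-12,6α-olide, via 11βH-dihydromicheliolide 3 (not isolated)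
Conditions: TsOH·H2O (10 mol %), CH2Cl2, rt, 12 h; then NaHCO3 (20 mol %), mCPBA (1.2 equiv), 0 °C → rt
Reagents that add atoms: mCPBA, O=C(OO)c1cccc(Cl)c1
Why: In this transannular epoxide–olefin (cation–olefin) cyclisation C1 of the E-olefin attacks C5 anti to the protonated oxirane (inversion gives 5αH, the 4α-OH is retained) and the C10 cation loses H-1, so cyclopentane and cycloheptene form together as Δ1(10)-olefin 3, after which Prilezhaev epoxidation of this most electron-rich olefin from the β-face (the established preference of the 11,13-dehydro analogue) fixes C1 and the C10–O bond in the absinthin configuration.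

**Step 3**
Reactants: 4 1β,10β-epoxy-4α-hydroxy-5αH,11βH-guaian-12,6α-olide
Product: 5 1β,10β-epoxy-5αH,11βH-guai-3-en-12,6α-olide (11βH,13-dihydroarglabin)
Conditions: Martin sulfurane (1.5 equiv), CH2Cl2, −20 °C → rt
Reagents that add atoms: none
Why: Martin sulfurane dehydration of the tertiary 4α-alkoxysulfonium under non-acidic conditions removes the anti H-3β (H-5α is syn to the leaving group and stays), giving the endocyclic Δ3 olefin as in the 11,13-dehydro series, with no new stereocentre and with the tetrasubstituted epoxide and the lactone untouched.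

**Step 4**
Reactants: 5 1β,10β-epoxy-5αH,11βH-guai-3-en-12,6α-olide (two molecules end up in the product)
Product: 8 (+)-absinthin, via 5αH-guaia-1,3-dienol 6 (not isolated), via 1αH-guaia-2,4-dienol 7 (not isolated)
Conditions: Cp2TiCl2 (2.5 equiv), Mn (8 equiv), degassed THF, rt, 1 h; aqueous work-up, short Florisil plug; then neat (trace BHT, Ar, dark), rt, 10 d
Reagents that add atoms: none
Why: Nugent–RajanBabu Ti(III) homolysis leaves the bulky Ti–O on the less congested C10 and the radical on C1, a second Cp2TiCl removes the weak allylic H-2 (mixed disproportionation, epoxide → allylic alcohol) to give 6 under neutral conditions, a suprafacial [1,5]-sigmatropic shift carries H-5α to C1α (7; all tautomers interconvert within hours while dimerisation takes days), and an endo Diels–Alder homodimerisation, α-face of the diene C2=C3–C4=C5 onto the α-face of the only unhindered olefin C2′=C3′ (both anti to C10), sets C2, C5, C2′ and C3′, as the 10-epi-acetate analogue of 7 is known to do neat at rt.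

**Compound list**
1 | (−)-parthenolide, 4α,5β-epoxygermacra-1(10)E,11(13)-dien-12,6α-olide | C/C1=C\CC[C@@]2(C)O[C@@H]2[C@H]3OC(=O)C(=C)[C@@H]3CC1 | starting material
2 | (11S)-11βH,13-dihydroparthenolide | C/C1=C\CC[C@@]2(C)O[C@@H]2[C@H]3OC(=O)[C@@H](C)[C@@H]3CC1 | intermediate
3 | 11βH,13-dihydromicheliolide, 4α-hydroxy-5αH,11βH-guai-1(10)-en-12,6α-olide | CC1=C2CC[C@@](C)(O)[C@@H]2[C@H]3OC(=O)[C@@H](C)[C@@H]3CC1 | intermediate
4 | 1β,10β-epoxy-4α-hydroxy-5αH,11βH-guaian-12,6α-olide | C[C@@]12O[C@@]13CC[C@@](C)(O)[C@@H]3[C@H]4OC(=O)[C@@H](C)[C@@H]4CC2 | intermediate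
5 | 1β,10β-epoxy-5αH,11βH-guai-3-en-12,6α-olide (11βH,13-dihydroarglabin) | C[C@@]12O[C@@]13CC=C(C)[C@@H]3[C@H]4OC(=O)[C@@H](C)[C@@H]4CC2 | intermediate
6 | 10β-hydroxy-5αH,11βH-guaia-1,3-dien-12,6α-olide | CC1=CC=C2[C@H]1[C@H]3OC(=O)[C@@H](C)[C@@H]3CC[C@]2(C)O | intermediate
7 | 10β-hydroxy-1αH,11βH-guaia-2,4-dien-12,6α-olide | CC1=C2[C@H]3OC(=O)[C@@H](C)[C@@H]3CC[C@](C)(O)[C@@H]2C=C1 | intermediate
8 | (+)-absinthin | CC1=C[C@@H]2[C@H]3[C@H](C(C)=C4[C@H]5OC(=O)[C@@H](C)[C@@H]5CC[C@](C)(O)[C@@H]43)[C@@]13[C@@H]2[C@@](C)(O)CC[C@H]1[C@H](C)C(=O)O[C@@H]13 | target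

**Total step count:** 4. **Longest linear sequence:** 4.

**Steps most likely to fail**

Step 4 is the riskiest. Both epoxide carbons are fully substituted, so Ti(III) may cleave C10–O instead, giving the 1β-ol with a Δ10(14) olefin. It may also deoxygenate the epoxide, and the diene tautomers are sensitive to air and to base. The fallback makes the C1–O cleavage regiospecific by design and sets out from 5. CrO3·3,5-dimethylpyrazole (CH2Cl2, −20 °C) oxidises the only allylic CH2 (C2) to 1β,10β-epoxy-2-oxo-5αH,11βH-guai-3-en-12,6α-olide F1. Hydrazine hydrate with catalytic AcOH in MeOH (0 °C → rt) converts this α,β-epoxy ketone into the epoxy-enone hydrazone F2. F2 collapses in a Wharton transposition to the C1=C2 olefin and the 10β-alcohol. The fallback comes back to the route at 6, and the H shift and dimerisation follow as written.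

Step 3 may give the exocyclic Δ4(15) olefin, or the acidic fluoroalcohol may damage the epoxide. The fallback gives up regioselective elimination and sets out from 4. Burgess reagent (toluene, 50 °C, syn-elimination) is allowed to deliver mainly 1β,10β-epoxy-5αH,11βH-guai-4(15)-en-12,6α-olide F3 together with some 5. The mixture is then converged by neutral radical (MHAT) olefin isomerisation with a Co(salen)Cl catalyst and catalytic PhSiH3 in benzene at rt. This moves the double bond into the ring through the C4 tertiary radical. The fallback comes back to the route at 5.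

In step 2 the cyclisation itself is reliable. The risk is that the peracid prefers the α-face in the 11,13-dihydro series, or that the one-flask sequence erodes the labile epoxide. The fallback inverts the facial outcome mechanistically and sets out from 3, isolated after the TsOH stage. NBS in aqueous acetone (0 °C) places bromonium on the same face the peracid would take. Water opens it anti at C10, the better cation site, to give 1α-bromo-4α,10β-dihydroxy-5αH,11βH-guaian-12,6α-olide F4. K2CO3 in acetone then closes the 10β-alkoxide onto C1 with inversion. The fallback comes back to the route at 4.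

**Further compounds**
F1 | step 4 | 1β,10β-epoxy-2-oxo-5αH,11βH-guai-3-en-12,6α-olide | C[C@@]12O[C@@]13C(=O)C=C(C)[C@@H]3[C@H]4OC(=O)[C@@H](C)[C@@H]4CC2
F2 | step 4 | epoxy-enone hydrazone (C2 hydrazone of F1) | C[C@@]12O[C@@]13C(=NN)C=C(C)[C@@H]3[C@H]4OC(=O)[C@@H](C)[C@@H]4CC2
F3 | step 3 | 1β,10β-epoxy-5αH,11βH-guai-4(15)-en-12,6α-olide | C[C@@]12O[C@@]13CCC(=C)[C@@H]3[C@H]4OC(=O)[C@@H](C)[C@@H]4CC2
F4 | step 2 | 1α-bromo-4α,10β-dihydroxy-5αH,11βH-guaian-12,6α-olide | C[C@@]1(O)[C@]2(Br)CC[C@@](C)(O)[C@@H]2[C@H]3OC(=O)[C@@H](C)[C@@H]3CC1
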